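The plan shrinks benzenoid ring B (C4a, C5–C8, C8a) of the naphthoquinone by one atom. Its methoxy-bearing C6 has only hydrogen-bearing neighbours, C5 and C7, and no other bond to the skeleton. This makes it the natural atom to add at the end. Dichlorocarbene is added to the C5=C7 alkene of a racemic 1-aryl-1H-indene. Opening of the gem-dichlorocyclopropane and loss of HCl create C5–C6 and C6–C7 in one operation, enlarge the five-membered ring to the arene and leave chlorine on C6 as the handle for methoxy. The indene already carries ring C on C8 and a 1,2,4-trimethoxybenzo ring, the masked quinone ring A.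

Key step: step 5

Remark: atoms keep the locants of the target (C1 and C4 carbonyl carbons, C2–OMe, C6–OMe, C8–aryl) in every precursor of the main route; all chiral intermediates are racemic, so each SMILES shows one enantiomer and only the relative configuration is meant.

Step 1
Reactants: 1 1-(2,4,5-trimethoxyphenyl)ethanone; 2 3,4-dimethoxybenzaldehyde (veratraldehyde)
Product: 3 (E)-3-(3,4-dimethoxyphenyl)-1-(2,4,5-trimethoxyphenyl)prop-2-en-1-one
Conditions: KOH (aq.), EtOH, rt
Reagents that add atoms: none
Why: Claisen–Schmidt condensation (crossed aldol condensation), in which only 1 can form an enolate and 2 is a non-enolisable aldehyde, and base-mediated E1cB loss of water under equilibrating conditions should give the conjugated E-enone.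

Step 2
Reactants: 3 (E)-3-(3,4-dimethoxyphenyl)-1-(2,4,5-trimethoxyphenyl)prop-2-en-1-one
Product: 4 (±)-3-(3,4-dimethoxyphenyl)-4,5,7-trimethoxy-2,3-dihydro-1H-inden-1-one
Conditions: CF3CO2H (0.05 M), 80 °C, sealed tube
Reagents that add atoms: none
Why: Aromatic Nazarov cyclisation (4π-conrotatory closure of the O-protonated aryl styryl ketone, equivalent to an intramolecular Friedel–Crafts alkylation), in which C8 is a para-methoxybenzyl-type cation, C8a is the only free position ortho to the carbonyl group and is activated by the adjacent methoxy group, and rearomatisation with tautomerisation should give the indanone, its single stereocentre C8 being formed without control because it is lost in step 5.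

Step 3
Reactants: 4 (±)-3-(3,4-dimethoxyphenyl)-4,5,7-trimethoxy-2,3-dihydro-1H-inden-1-one
Product: 5 (±)-cis-3-(3,4-dimethoxyphenyl)-4,5,7-trimethoxy-2,3-dihydro-1H-inden-1-ol
Conditions: NaBH4, MeOH/THF, 0 °C to rt; neutral aqueous work-up
Reagents that add atoms: none
Why: Borohydride 1,2-reduction of the aryl ketone, with hydride delivered to the face of the flat indanone opposite to ring C so that the cis alcohol should prevail (substrate control), which is of no consequence because both epimers give the same alkene.

Step 4
Reactants: 5 (±)-cis-3-(3,4-dimethoxyphenyl)-4,5,7-trimethoxy-2,3-dihydro-1H-inden-1-ol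
Product: 7 (±)-1-(3,4-dimethoxyphenyl)-4,6,7-trimethoxy-1H-indene, via sulfamate ester 6 (not isolated)
Conditions: Burgess reagent (MeO2CN(−)SO2N(+)Et3, 1.4 equiv), toluene, rt to 50 °C; short neutral silica plug, used at once
Reagents that add atoms: none
Why: Burgess dehydration, in which the alcohol is sulfonylated to 6 and an intramolecular syn elimination (Ei) removes a hydrogen from C7, the only carbon with β-hydrogens, in a medium that holds neither free amine nor strong acid, so that the C5=C7 alkene should neither migrate nor dimerise.

Step 5
Reactants: 7 (±)-1-(3,4-dimethoxyphenyl)-4,6,7-trimethoxy-1H-indene; 8 sodium trichloroacetate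
Product: 10 6-chloro-8-(3,4-dimethoxyphenyl)-1,2,4-trimethoxynaphthalene, via gem-dichlorocyclopropane 9 (not isolated)
Conditions: 8 (4 equiv, added in portions), DME, reflux (85 °C), N2
Reagents that add atoms: sodium trichloroacetate 8, [Na+].[O-]C(=O)C(Cl)(Cl)Cl
Why: Thermal decarboxylation of 8 releases electrophilic singlet dichlorocarbene, which adds in a concerted cheletropic [2+1] fashion to C5=C7, the most electron-rich π bond of 7 because it is conjugated with the ortho and para methoxy groups of the benzo ring, and this closes the three-membered ring of 9. The endo chloride then leaves while the C5–C7 bond breaks in a disrotatory two-electron electrocyclic opening (cyclopropyl to allyl cation), so the six-membered ring arises by ring expansion and not by a new cyclisation, the charge at C5 being carried by the same methoxy groups. Loss of the doubly benzylic C8 proton aromatises ring B and erases all three stereocentres, so neither the face of carbene attack (expected anti to ring C) nor the racemic nature of 7 matters. The closest known reaction is the dihalocarbene ring enlargement of indenes to 2-halonaphthalenes, the carbocyclic counterpart of the Ciamician–Dennstedt reaction. Two selectivities are needed: alkene over methoxyarenes, secured by the far higher reactivity of a styrene-type double bond towards dichlorocarbene and by a limited excess of 8, and retention of the alkene at C5=C7, since after a shift to C7=C8 the carbon would enter between C7 and C8. The latter is secured by excluding hydroxide, alkoxide and amine bases, by adding 8 in portions so that little trichloromethyl anion is ever present, and by the clash between ring C and the C1 methoxy group, which lowers the gain of the conjugated isomer.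

Step 6
Reactants: 10 6-chloro-8-(3,4-dimethoxyphenyl)-1,2,4-trimethoxynaphthalene
Product: 11 8-(3,4-dimethoxyphenyl)-1,2,4,6-tetramethoxynaphthalene
Conditions: Pd2(dba)3 (2 mol %), tBuBrettPhos (5 mol %), NaOtBu, MeOH (5 equiv), 1,4-dioxane, 60 °C
Reagents that add atoms: methanol, CO
Why: Palladium-catalysed C–O cross-coupling (Buchwald–Hartwig etherification), in which the unhindered C6–Cl bond adds oxidatively to zerovalent palladium, methoxide replaces chloride and the bulky biaryl phosphine favours reductive elimination over β-hydride elimination, all other groups being inert aryl methyl ethers.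

Step 7
Reactants: 11 8-(3,4-dimethoxyphenyl)-1,2,4,6-tetramethoxynaphthalene
Product: 12 8-(3,4-dimethoxyphenyl)-2,6-dimethoxynaphthalene-1,4-dione
Conditions: (NH4)2Ce(NO3)6 (2.5 equiv), MeCN/H2O, 0 °C
Reagents that add atoms: water, O
Why: Oxidative demethylation of a hydroquinone dimethyl ether by tetravalent cerium, in which two one-electron oxidations of the most electron-rich ring, the only one with a para-dimethoxy pair (C1/C4), each followed by addition of water and loss of methanol, should give the para-quinone, while C2–OMe survives as a vinylogous ester and rings B and C, which lack para-dioxygenation, stay intact.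

Compound list
1 | 1-(2,4,5-trimethoxyphenyl)ethanone | COc1cc(OC)c(C(C)=O)cc1OC | starting material
2 | 3,4-dimethoxybenzaldehyde (veratraldehyde) | COc1ccc(C=O)cc1OC | starting material
3 | (E)-3-(3,4-dimethoxyphenyl)-1-(2,4,5-trimethoxyphenyl)prop-2-en-1-one | COc1cc(OC)c(C(=O)/C=C/c2ccc(OC)c(OC)c2)cc1OC | intermediate
4 | (±)-3-(3,4-dimethoxyphenyl)-4,5,7-trimethoxy-2,3-dihydro-1H-inden-1-one | O=C1C[C@H](c2ccc(OC)c(OC)c2)c2c1c(OC)cc(OC)c2OC | intermediate
5 | (±)-cis-3-(3,4-dimethoxyphenyl)-4,5,7-trimethoxy-2,3-dihydro-1H-inden-1-ol (1R*,3R*) | O[C@@H]1C[C@H](c2ccc(OC)c(OC)c2)c2c1c(OC)cc(OC)c2OC | intermediate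
6 | triethylammonium salt of the N-(methoxycarbonyl)sulfamate ester of 5 (O-sulfonylated at the carbinol, cis) | CC[NH+](CC)CC.COC(=O)[N-]S(=O)(=O)O[C@@H]1C[C@H](c2ccc(OC)c(OC)c2)c2c1c(OC)cc(OC)c2OC | intermediate
7 | (±)-1-(3,4-dimethoxyphenyl)-4,6,7-trimethoxy-1H-indene | COc1cc(OC)c2C=C[C@H](c3ccc(OC)c(OC)c3)c2c1OC | intermediate
8 | sodium trichloroacetate | [Na+].[O-]C(=O)C(Cl)(Cl)Cl | starting material
9 | (±)-1,1-dichloro-6-(3,4-dimethoxyphenyl)-2,4,5-trimethoxy-1,1a,6,6a-tetrahydrocyclopropa[a]indene, ring C anti to the CCl2 bridge | COc1cc(OC)c2c(c1OC)[C@@H](c1ccc(OC)c(OC)c1)[C@H]1[C@@H]2C1(Cl)Cl | intermediate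
10 | 6-chloro-8-(3,4-dimethoxyphenyl)-1,2,4-trimethoxynaphthalene | COc1cc(OC)c2cc(Cl)cc(-c3ccc(OC)c(OC)c3)c2c1OC | intermediate
11 | 8-(3,4-dimethoxyphenyl)-1,2,4,6-tetramethoxynaphthalene | COc1cc(OC)c2cc(OC)cc(-c3ccc(OC)c(OC)c3)c2c1OC | intermediate
12 | 8-(3,4-dimethoxyphenyl)-2,6-dimethoxynaphthalene-1,4-dione | COC1=CC(=O)c2cc(OC)cc(-c3ccc(OC)c(OC)c3)c2C1=O | target

Total steps: 7. Longest linear sequence: 7 steps (1 or 2 to 12).

Steps most likely to fail

1. Step 5.
- **What may go wrong:** The C8–H of 7 is doubly benzylic and allylic. Proton transfer to the short-lived trichloromethyl anion could start a chain of deprotonation and reprotonation that moves the alkene from C5=C7 to C7=C8 before the carbene arrives, so the new carbon would enter between C7 and C8. A second carbene addition to the electron-rich product and slow opening of 9 are smaller concerns.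
- **Fallback (from 4, back at 11, replacing steps 3 to 6):** The missing ring atom is inserted next to the carbonyl group instead of into an alkene. Homologation of 4 with Me3SiCHN2 and BF3·OEt2 (CH2Cl2, −40 °C), in which the electron-rich aryl group migrates, should give the C-silylated 2-tetralone F1. This loses silicon on work-up with dilute acid to give the 4-aryl-2-tetralone F2. In this variant the carbonyl carbon of 4 ends up as C6 with its oxygen function in place, and the inserted carbon as C5. HC(OMe)3 with catalytic TsOH in MeOH should give the conjugated methyl enol ether F3, and one equivalent of DDQ (toluene, 0 °C) should aromatise it to 11.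

2. Step 2.
- **What may go wrong:** Closure has to occur at a position that is activated by one ortho methoxy group only and is deactivated by the protonated carbonyl group. It may therefore be slower than three competing processes: attack of the neighbouring C4 methoxy oxygen on the benzylic cation with loss of its methyl group, acid cleavage of the aryl–acyl bond, and intermolecular alkylation.
- **Fallback (from 1, back at 4):** The acceptor is made more electrophilic instead of forcing the acid. Claisen condensation of 1 with dimethyl carbonate (NaH, THF, reflux) should give the β-keto ester F4. Knoevenagel condensation with 2 (piperidine, AcOH, toluene, water separator) should give the alkylidene β-keto ester F5. A polarised Nazarov cyclisation with catalytic Cu(OTf)2 (ClCH2CH2Cl, 60 °C) should give the trans indanone ester F6. Krapcho-type dealkoxycarbonylation in wet DMSO at 130 °C then returns 4.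

3. Step 4.
- **What may go wrong:** The carbinol carbon C5 ionises very easily, so the ion pair from 6 may collapse by C–N bond formation instead of losing a proton. The electron-rich, C8–H-acidic alkene may also dimerise on acidic media or shift its double bond on basic ones during isolation.
- **Fallback (from 4, back at 7, replacing steps 3 and 4):** The alkene is made by enolisation and C–O reduction instead of elimination. Tf2O and 2,6-di-tert-butyl-4-methylpyridine (CH2Cl2, 0 °C) should give the enol triflate F7. Hydride transfer from Bu3SnH with Pd(PPh3)4 and LiCl (THF, 50 °C), a neutral medium, should then replace the triflate by hydrogen to give 7.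

Further compounds
F1 | step 5 | (±)-4-(3,4-dimethoxyphenyl)-5,6,8-trimethoxy-1-(trimethylsilyl)-3,4-dihydronaphthalen-2(1H)-one (mixture at C1) | C[Si](C)(C)C1C(=O)C[C@H](c2ccc(OC)c(OC)c2)c2c1c(OC)cc(OC)c2OC
F2 | step 5 | (±)-4-(3,4-dimethoxyphenyl)-5,6,8-trimethoxy-3,4-dihydronaphthalen-2(1H)-one | O=C1C[C@H](c2ccc(OC)c(OC)c2)c2c(C1)c(OC)cc(OC)c2OC
F3 | step 5 | (±)-1-(3,4-dimethoxyphenyl)-3,5,7,8-tetramethoxy-1,2-dihydronaphthalene | COC1=Cc2c(OC)cc(OC)c(OC)c2[C@@H](c2ccc(OC)c(OC)c2)C1
F4 | step 2 | methyl 3-oxo-3-(2,4,5-trimethoxyphenyl)propanoate | COC(=O)CC(=O)c1cc(OC)c(OC)cc1OC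
F5 | step 2 | methyl 3-(3,4-dimethoxyphenyl)-2-(2,4,5-trimethoxybenzoyl)prop-2-enoate (E/Z mixture, both isomers converge) | COC(=O)C(=Cc1ccc(OC)c(OC)c1)C(=O)c1cc(OC)c(OC)cc1OC
F6 | step 2 | methyl (±)-trans-3-(3,4-dimethoxyphenyl)-4,5,7-trimethoxy-1-oxo-2,3-dihydro-1H-indene-2-carboxylate | COC(=O)[C@@H]1C(=O)c2c(OC)cc(OC)c(OC)c2[C@H]1c1ccc(OC)c(OC)c1
F7 | step 4 | (±)-1-(3,4-dimethoxyphenyl)-4,6,7-trimethoxy-1H-inden-3-yl trifluoromethanesulfonate | COc1cc(OC)c2C(OS(=O)(=O)C(F)(F)F)=C[C@H](c3ccc(OC)c(OC)c3)c2c1OC
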